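**Two numbers.** The north run is the neighbour to read: by 1.33 min it had made 9.6% of D, yet from 4.00 min to 8.00 min it gained 1.5 percentage points, a pace 19.2 times slower, although D is made from G and Q and Q by then read 80.4%, more than the earlier 58.6%.

| flask | Z | G | remark | time |
|---|---|---|---|---|
| west | 0.50 M | 0.32 M | run made earlier |  |
| north-west | 0.50 M | 0.67 M | run made earlier |  |
| north | 0.50 M | 1.6 M | run made earlier |  |
| Wednesday's | 0.50 M | 0.250 M |  | 10 min |
| Thursday's | 0.50 M | 1.25 M |  | 10 min |
| Tuesday's | 0.50 M | 1.50 M |  | 10 min |

| run | time / min | D / % | Q / % |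
|---|---|---|---|
| west | 1.33 | 0 | 5.8 |
| west | 3.00 | 0.2 | 9.3 |
| west | 4.00 | 0.9 | 9.3 |
| west | 6.00 | 0 | 9.6 |
| west | 8.00 | 0.1 | 9.4 |
| north-west | 0.667 | 0.3 | 11.3 |
| north-west | 2.00 | 1.8 | 27.6 |
| north-west | 3.00 | 1.5 | 32.9 |
| north-west | 5.00 | 2.2 | 38.5 |
| north-west | 8.00 | 2.3 | 40.9 |
| north | 1.33 | 9.6 | 58.6 |
| north | 3.00 | 13.8 | 76.2 |
| north | 4.00 | 14.9 | 79.0 |
| north | 6.00 | 15.9 | 79.9 |
| north | 8.00 | 16.4 | 80.4 |

(scatter of a reading: 0.3 percentage points)

- for Q the L are counted in
- as a solid, counted per litre of solution: L
- reactions considered so far: G + X -> Q; G + Q -> D; Q -> J; Z + G -> X; L <-> Q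

- how much D is there at the end, in percent of the Z charged: for each flask in turn (Wednesday's, Thursday's, Tuesday's)

**Clearing it.** Counting two G in each Q and 3 in each D, and leaving out X and J, which were not read, the north run still held about 0.562 M of G at 6.00 min, about a third of its charge, and that fall in G is too small to account for the slowing. But the Q reading counts the crystals L, so I take it that G meets dissolved Q, held near saturation while crystals stand, which makes D pseudo-first-order in G.

**Creep constant.** You can therefore read the share of the G left that goes into D each minute while crystals stand, the creep constant 0.00333 min⁻¹, a rough reading, each D reading scattering by 0.3 points.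

**My reckoning.** Carried to 10 min with G held at that figure, my reckoning puts the north run at 17.1% of D. Tuesday's flask is charged with less G, and scaling D by the charge, my own assumption, gives 16.1% for Tuesday's flask.

The forecast, reasoning that “Q must therefore be locked up as crystals, leaving little in solution”, gives 0.1% for Wednesday's flask, 12% for Thursday's and 15% for Tuesday's, its Tuesday's figure lying below mine.

**The result.** D ends at 0.185% in Wednesday's flask, 10.9% in Thursday's and 15.9% in Tuesday's, where 79.4% of the Z charged stands as L within the 81.1% of Q.

    G + X → Q (k = 1.40 L mol⁻¹ min⁻¹)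
    G + Q → D (k = 0.530 L mol⁻¹ min⁻¹)
    Q → J (k = 0.0620 min⁻¹)
    Z + G → X (k = 2.40 L mol⁻¹ min⁻¹)
    L ⇌ Q, rate k5*(cs5 - [Q]) while solid is left; crystals form when [Q] > cs5 (solubility = 8.70 mM, k = 2.70 min⁻¹)

**Creep again.** In Tuesday's flask G falls from 0.421 M at 10.0 min to 0.287 M at 100 min, and the creep constant on their mean gives 21 points of further D, less than the 27 points the flask gains. In Thursday's flask, over the same span, it gives 10 points against a gain of 13 points.

The runs come from a simulation with constants of no real substance; noise was put on by code.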